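**Retrosynthetic overview**
- The target is the formal (S)-adduct of 2-aminoimidazole (through its C4–H) across one C=C of a C2v-symmetric 2-amino-4,5-bis[(E)-3-(4,5-dibromopyrrole-2-carboxamido)prop-1-enyl]imidazole. The bond cut is C(sp3)–C4 of the monosubstituted imidazole.
- The symmetric bis-amide comes from 4,5-bis[(E)-3-aminopropenyl]-2-aminoimidazole and two equivalents of 4,5-dibromo-2-(trichloroacetyl)pyrrole by N-acylation.
- The triamine comes from Boc removal and double dehydration of a bis-carbinol, itself from 2-aminoimidazole and two equivalents of N-Boc-3-aminopropanal (C–C bonds at C4 and C5).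
- No ring is built. Both 2-aminoimidazoles come intact from 2-aminoimidazole (first as the core, last as the nucleophile) and both pyrroles from the acyl donor. The only stereocentre is made in the last step.

Assumption: the target is handled as the neutral free base (isolated as a TFA salt, any NH tautomer), its stereocentre is (S) by CIP, and the sense of induction of the chiral phosphate in Step 4 must be found by experiment; the TRIP enantiomer that gives the (S)-product is meant.

**Step 1**
Reactants: 1, 2-aminoimidazole (bought as hemisulfate); 2, tert-butyl (3-oxopropyl)carbamate (3 equiv)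
Product: 3, 2-amino-4,5-bis[3-(Boc-amino)-1-hydroxypropyl]-1H-imidazole (meso/rac mixture at the two carbinol carbons)
Conditions: Na2CO3 (1.1 equiv), H2O/THF 1:1, 35 °C, 72 h
Reagents that add atoms: tert-butyl (3-oxopropyl)carbamate, CC(C)(C)OC(=O)NCCC=O (reactant 2, two molecules incorporated)
Why: Ahond–Horne hydroxyalkylation (aldol-type electrophilic substitution at the enamine-like C4/C5 of free-base 2-aminoimidazole by an aldehyde), pushed to double addition with excess aldehyde; mono-addition is established and the second addition is an extension that relies on the C5 nucleophilicity of a 4-alkyl-2-aminoimidazole; the two carbinol centres form unselectively and are destroyed in Step 2.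

**Step 2**
Reactants: 3
Product: 4, 4,5-bis[(E)-3-aminoprop-1-en-1-yl]-1H-imidazol-2-amine (isolated as the tris-TFA salt)
Conditions: TFA/CH2Cl2 1:1, 0 °C to rt, 1 h; then neat TFA, 55 °C, 6 h; evaporate
Reagents that add atoms: none
Why: Boc acidolysis occurs first (so the carbamate carbonyl cannot trap the cation), then E1 dehydration through the 2-amino-4-alkylidene-4H-imidazolium (azafulvenium) cation, whose only β-hydrogens are on the CH2, giving the conjugated (E)-alkenes; no free imidazole C–H is present to intercept the cation.

**Step 3**
Reactants: 4; 5, 2,2,2-trichloro-1-(4,5-dibromo-1H-pyrrol-2-yl)ethan-1-one (2.1 equiv)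
Product: 6, 2-amino-4,5-bis[(E)-3-(4,5-dibromo-1H-pyrrole-2-carboxamido)prop-1-en-1-yl]-1H-imidazole (C2v-symmetric, achiral)
Conditions: Na2CO3 (4 equiv), DMF, rt, 16 h
Reagents that add atoms: 4,5-dibromo-2-(trichloroacetyl)pyrrole, O=C(c1cc(Br)c(Br)[nH]1)C(Cl)(Cl)Cl (transfers two 4,5-dibromopyrrole-2-carbonyl groups; CHCl3 is lost)
Why: haloform-type N-acylation by a 2-(trichloroacetyl)pyrrole, the standard end-game for oroidin-type amides; the primary allylic amines react while the amidine-like 2-aminoimidazole nitrogen does not.

**Step 4 (key step)**
Reactants: 6; 1, 2-aminoimidazole (free base, 3 equiv, liberated from the hemisulfate with NaOMe/MeOH)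
Product: 7, the target, N-[(3S)-3-(2-amino-1H-imidazol-4-yl)-3-{2-amino-5-[(1E)-3-(4,5-dibromo-1H-pyrrole-2-carboxamido)prop-1-en-1-yl]-1H-imidazol-4-yl}propyl]-4,5-dibromo-1H-pyrrole-2-carboxamide
Conditions: TRIP [3,3′-bis(2,4,6-triisopropylphenyl)-BINOL hydrogen phosphate] (30 mol %; catalyst antipode chosen for (S)-7), CHCl3/THF 3:1 (0.02 M), 45 °C, stop at about 80% conversion; RP-HPLC (MeCN/H2O, 0.1% TFA)
Reagents that add atoms: 2-aminoimidazole, Nc1ncc[nH]1 (reactant 1, fully incorporated)
Why: Proposed new method: the phosphoric acid shuttles a proton to the terminal vinyl carbon (the CH next to CH2N) of one of the two equivalent alkenyl arms of 6, giving a dearomatised azafulvenium paired with the chiral phosphate; the phosphate hydrogen-bonds both the cation N–H and the N–H of incoming 2-aminoimidazole, which attacks the α-carbon through C4 on one enantioface to set the (S) stereocentre, and proton loss re-aromatises both rings; the other arm stays (E)-alkenyl, and mono-addition is favoured because the cross-conjugated divinyl system is protonated more easily than the mono-vinyl product; closest known reactions are chiral-phosphoric-acid Friedel–Crafts hydroarylations through alkylideneindoleninium or (aza)quinone-methide ion pairs and the acid-mediated C4 coupling of 2-aminoimidazole with stabilised cations.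

**Compound list**
1 | 2-aminoimidazole (1H-imidazol-2-amine; bought as hemisulfate) | Nc1ncc[nH]1 | starting material
2 | tert-butyl (3-oxopropyl)carbamate (N-Boc-3-aminopropanal) | CC(C)(C)OC(=O)NCCC=O | starting material
3 | 2-amino-4,5-bis[3-(Boc-amino)-1-hydroxypropyl]-1H-imidazole (diastereomer mixture) | CC(C)(C)OC(=O)NCCC(O)c1nc(N)[nH]c1C(O)CCNC(=O)OC(C)(C)C | intermediate
4 | 4,5-bis[(E)-3-aminoprop-1-en-1-yl]-1H-imidazol-2-amine (tris-TFA salt) | NC/C=C/c1nc(N)[nH]c1/C=C/CN | intermediate
5 | 2,2,2-trichloro-1-(4,5-dibromo-1H-pyrrol-2-yl)ethan-1-one | O=C(c1cc(Br)c(Br)[nH]1)C(Cl)(Cl)Cl | starting material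
6 | 2-amino-4,5-bis[(E)-3-(4,5-dibromo-1H-pyrrole-2-carboxamido)prop-1-en-1-yl]-1H-imidazole | Nc1nc(/C=C/CNC(=O)c2cc(Br)c(Br)[nH]2)c(/C=C/CNC(=O)c2cc(Br)c(Br)[nH]2)[nH]1 | intermediate
7 | CID11411715, (S)-configured | Nc1ncc([C@H](CCNC(=O)c2cc(Br)c(Br)[nH]2)c2[nH]c(N)nc2/C=C/CNC(=O)c2cc(Br)c(Br)[nH]2)[nH]1 | target

**Totals**
Total steps: 4. Longest linear sequence: 4 (1 + 2 → 3 → 4 → 6 → 7; compounds 5 and 1 enter as bought reagents).

**Steps most likely to fail**
1. Step 4. Risks: low ee or rate with strongly basic, polar partners; over-addition to the second alkene; intramolecular attack of the new imidazole C5–H on the remaining arm to give a six-membered ring; pyrrole N/C3 cyclisation.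
   Fallback: give up catalytic asymmetric induction. Run the same C–C coupling racemically under achiral Brønsted acid (TFA or MsOH, Horne-type) and separate the enantiomers of 7 by preparative chiral HPLC or by diastereomeric salt crystallisation with a dibenzoyl tartaric acid.
2. Step 1. Risks: the reaction stops at mono-hydroxyalkylation, or N,O-aminal by-products form.
   Fallback: build the symmetric dialkenyl core by cross-coupling instead of aldehyde condensation. Take N-SEM-4,5-diiodoimidazole through a double Suzuki–Miyaura coupling with (E)-3-(Boc-amino)prop-1-enyl-Bpin, then C2 lithiation/TsN3 azidation, Staudinger reduction and acid deprotection to reach 4.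
3. Step 2. Risks: incomplete elimination, or oligomerisation of the vinyl-aminoimidazole under hot acid.
   Fallback: omit the discrete diene. Remove Boc only, acylate the bis-carbinol diamine with 5, and use the bis-carbinol as the azafulvenium precursor in the phosphoric-acid step (stereoablative SN1 replacement of one OH by 1), then dehydrate the remaining carbinol last.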